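In a closed flask partner is conserved: each molecule charged is still partner, or sits in intermediate or target, or has gone some other way. We watch this balance through the runs below.

| setting | ochre | green | red | flask |
|---|---|---|---|---|
| substrate | 0.050 M | 0.050 M | 0.075 M | 0.050 M |
| partner | 0.030 M | 0.045 M | 0.060 M | 0.0600 M |
| second reagent | 0.0475 M | 0.0475 M | 0.0475 M | 0.0475 M |
| remark | run made earlier | run made earlier | run made earlier |  |
| time |  |  |  | 40 h |

| run | time / h | intermediate / % | target / % |
|---|---|---|---|
| ochre | 1.50 | 19.2 | 1.2 |
| ochre | 3.00 | 27.4 | 3.5 |
| ochre | 8.00 | 32.9 | 13.5 |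
| ochre | 15.0 | 27.5 | 24.9 |
| ochre | 30.0 | 16.2 | 37.8 |
| green | 1.50 | 27.0 | 1.4 |
| green | 3.00 | 38.2 | 5.0 |
| green | 8.00 | 43.2 | 17.4 |
| green | 15.0 | 37.0 | 32.0 |
| green | 30.0 | 25.1 | 49.4 |
| red | 1.50 | 31.7 | 2.2 |
| red | 3.00 | 41.2 | 6.3 |
| red | 8.00 | 43.9 | 18.5 |
| red | 15.0 | 37.2 | 29.8 |
| red | 30.0 | 26.5 | 41.6 |

(scatter of a reading: 0.3 percentage points)

- time up to 40 h at which intermediate stands highest
- the amount of intermediate, in percent of the substrate charged, at that time



The capture is the share of charged partner found in intermediate plus target, counted as if each holds one partner. At its last reading the green run, with 0.900 equivalents of partner to substrate, captures 82.8%. The missing share also counts any partner still unreacted. Dividing that share by the equivalents gives 0.191, which we call the loss per equivalent, s. The ochre run gives 0.167 and the red run 0.186.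

We take the green value because its equivalents, higher than those of the ochre and red runs, stand nearest the flask's 1.20. Partner then reaches 92.4% of the substrate charged, less than the whole. So by this reckoning partner, though charged in excess, is in effect the limiting reagent. The highest intermediate reading of the green run was 58.0% of the sum at its last reading, which puts our estimate of the flask's peak near 53.6%. We expect it before the time of that green reading, 8.00 h, since the flask holds more partner.

The forecast gives 52.5% at 6 h, lower than our figure: “I therefore peaks near 6 h at about 52–53%, where formation equals onward loss at about 3.5%/h.”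

    2 partner → self-condensation product (k = 0.0166 M⁻¹ min⁻¹)
    second reagent + intermediate → target (k = 0.0246 M⁻¹ min⁻¹)
    substrate + partner → intermediate (k = 0.110 M⁻¹ min⁻¹)
    second reagent ⇌ dormant form (K = 1.70, k = 4.76 × 10⁻⁵ min⁻¹)

The flask gives 52.1% at 6.38 h, and the forecast holds on both; a flask with twice the partner and all other amounts as they are peaks at 4.52 h. After 400 h the flask holds 92.6% of the substrate charged as target plus intermediate, against our 92.4%, with partner at 0% of its own charge and substrate at 7.39%. For a neighbour charged with 0.085 M of substrate, s gives 61.1%; after 40.0 h that neighbour holds 62.2% of its substrate charged as target plus intermediate, with partner at 0.00619% of its own charge.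

All runs were computed on assumed constants; the scatter is artificial.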